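The easy step came first. In the oak flask, which is the flask asked about, each pair of readings made up about the whole charge, such as 54.9% target with 45.0% starting material. So I counted in fractions of the charge.

common to all: starting material 0.87 M; free catalyst 0.2 mol%
- oak: reagent 1.1 equiv; second substrate 0.20 equiv; the very flask that is asked about, followed so far
- larch: reagent 1.7 equiv; second substrate 0.20 equiv; run made earlier
- flask: reagent 1.10 equiv; second substrate 0.200 equiv; time 8.0 d

| run | time / d | target / % | starting material / % |
|---|---|---|---|
| oak | 0.417 | 23.8 | 76.0 |
| oak | 1.25 | 43.4 | 57.0 |
| oak | 2.50 | 54.9 | 45.0 |
| oak | 4.00 | 62.1 | 38.3 |
| oak | 5.00 | 64.4 | 35.1 |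
| oak | 6.00 | 66.6 | 34.0 |
| larch | 0.625 | 44.4 | 55.5 |
| larch | 1.25 | 60.8 | 39.2 |
| larch | 2.08 | 70.7 | 28.9 |
| larch | 2.50 | 74.3 | 25.6 |
| larch | 3.00 | 78.3 | 22.4 |
| larch | 4.00 | 82.0 | 18.2 |

(scatter of a reading: 0.3 percentage points)

- target that was removed still counts
- the earlier runs were read with a standard deviation of 0.3 percentage points
- additions bring no volume worth counting

- zeta: at 8.0 d add free catalyst, 100% of the amount charged, then wait 8.0 d
- alpha: at 8.0 d take out 90% of the target then present, then wait 8.0 d
- beta: change nothing and wait 8.0 d more

- target, in percent of the starting material first charged, at 8.0 d
- the remedy with the largest gain of target, or "none" below 2 percentage points (zeta / alpha / beta / none)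
- target present, with what was taken out counted in, in percent of the starting material first charged, after zeta
- target present, with what was taken out counted in, in percent of the starting material first charged, after beta

I built the oak flask up one process at a time.

1. Main step alone, with steady catalyst: the rate followed starting material times reagent. Scaled from the first oak reading, this gave 88.8% target at 8.0 d.

2. Second substrate added: I supposed that it also uses reagent and took its quick step as finished. What it leaves is the spare reagent, the reagent charge less the second substrate charge, in equivalents of starting material: 0.900. That is less than the starting material, so reagent became the limiting reagent, and the same reckoning fell to 81.7%.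

3. The rest: at 6.00 d the oak flask read 66.6%, less than this reckoning gave for that time. Something slowed the flask further. Carrying on the last span's gain per ratio of time, I committed to 69.8%. That lay below the spare reagent, so I expected reagent to remain for fresh catalyst to use.

The forecast said 69%, slightly under my figure. It chose zeta, with 82% after zeta and 71% after beta, on the ground that “the decline follows time, not product”.

The flask gave 69.3%. The best remedy was zeta, gaining 11 percentage points against 5.2 points for beta, with 80.1% after zeta and 74.5% after beta.

    second substrate + reagent + free catalyst → free catalyst + second product (k = 48.0 /M²/h)
    starting material + reagent + free catalyst → free catalyst + target (k = 21.7 /M²/h)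
    2 free catalyst → spent catalyst (k = 5.68 /M/h)

At 0.770 d the half-life of second substrate by its step was 0.86 d, shorter than the 1.9 d of starting material by its own. At 8.00 d the flask held 7.32% of its second substrate and 20.1% of its reagent. In this flask the target, 69.3%, stood below the spare reagent, 90.0% of the starting material charged. In the neighbour with 0.660 equiv of reagent the target, 44.6%, stood below a spare reagent of 46.0%.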